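The epsilon and alpha runs, with the same charge of coupling partner, cannot both be one first-order reaction of the solid substrate. Such a reaction converts the same fraction of any charge in a given time, but at 2.50 min the epsilon run shows 14.9% and the alpha run 7.9%.

| setting | epsilon | alpha | beta | flask |
|---|---|---|---|---|
| solid substrate | 0.34 M | 0.75 M | 0.50 M | 0.50 M |
| coupling partner | 1 M | 1 M | 2 M | 1.00 M |
| remark | run made earlier | run made earlier | run made earlier |  |
| time |  |  |  | 2.0 min |

| run | time / min | target / % |
|---|---|---|
| epsilon | 0.200 | 0 |
| epsilon | 0.333 | 2.5 |
| epsilon | 0.500 | 2.7 |
| epsilon | 0.833 | 3.4 |
| epsilon | 1.33 | 7.4 |
| epsilon | 2.50 | 14.9 |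
| alpha | 0.167 | 0.2 |
| alpha | 0.500 | 1.4 |
| alpha | 0.833 | 1.7 |
| alpha | 1.33 | 3.2 |
| alpha | 2.00 | 7.7 |
| alpha | 2.50 | 7.9 |
| beta | 0.200 | 0.6 |
| beta | 0.667 | 5.9 |
| beta | 1.00 | 6.8 |
| beta | 1.50 | 7.9 |
| beta | 2.50 | 15.0 |

(scatter of a reading: 1 percentage point)

So multiply each fraction by its charge. You get 0.0507 M and 0.0592 M, close together although the charge differs 2.21-fold. The readings look apparently zero order in the charge. Divide by the time and average, and you have the output rate, the fraction made times the charge, per minute: 0.0220 M/min. But the last reading of the beta run, with twice the partner and a charge of solid substrate between the other two, gives 0.0300 M/min. That is 1.36 times as much, so the partner counts, though less than in proportion.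

- target at 2.0 min, in percent of the solid substrate charged
- the change that raises the amount of target at 2.0 min, in percent of the solid substrate charged most ("none" if none brings more than 2 percentage points) (north-west / east / south-east / none)
- amount of target at 2.0 min, in percent of the solid substrate charged, after south-east

- north-west: doubling the amount of coupling partner, all else as stated
- east: doubling the solubility of the solid substrate, all else as stated
- south-east: doubling the dissolution coefficient of the solid substrate, all else as stated

- given per volume of solution although it is solid: solid substrate
- at the start none of the solid substrate is in solution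

My reckoning for the flask is output rate times time, divided by the charge: 8.79%. The forecast differs slightly: 8.5%, range 7% to 10%. It picks east and puts south-east at 11%, range 9% to 14%. Its ground: “the rate doesn't depend on solid loading”.

The flask gives 9.58%. The best change is east, worth 7.1 percentage points, and south-east gives 12.9%.

    dissolved substrate + target → side product (k = 0.00990 /M/s)
    solid substrate ⇌ dissolved substrate, rate k2*(cs2 - [dissolved substrate]) while solid is left; crystals form when [dissolved substrate] > cs2 (solubility = 0.240 M, k = 0.0180 /s)
    2 coupling partner → self-condensation product (k = 0.0140 /M/s)
    dissolved substrate + coupling partner → target (k = 0.0100 /M/s)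

Part of what holds the flask at 9.58% is the low solubility of dissolved substrate together with the loss of coupling partner to self-condensation product. The run without the low solubility gives 27.6%, and the run without self-condensation gives 23.2%. Now carry the output rate to the neighbour flask with 1.2 M of solid substrate, other settings unchanged: it gives 3.66%. The computed result there is 3.99%.

All runs were generated by integration with constants of no real substance, noise included.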